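## Retrosynthetic overview

1. Feature: in ring B of the quinone (C1 carbonyl, C2–OH, C3–alkyl, C4 carbonyl), C2 has the oxidation level of a carboxyl carbon and C3 is the α-carbon of the aryl ketone C4. The C2–C3 bond is therefore an intramolecular Claisen (Dieckmann) bond, and C1 can enter as a plain benzylic CH2.
2. Late stage: take off the acetate (last-step acetylation of the free (S)-alcohol) and the C1 oxygen (autoxidation) to reach a 2-alkylnaphthalene-1,3-diol. Then cut C2–C3 to a methyl 2-acylarylacetate carrying the silyl-protected (S)-side chain.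
3. The ortho pair (C8a–CH2CO2Me and C4a–acyl) comes from oxidative cleavage of the C=C bond of a 3-alkylindene. The indene is made from 4,6,7-trimethoxyindan-1-one and a four-carbon organomagnesium reagent derived from (S)-butane-1,3-diol, the source of the only stereocentre.
4. The indanone arises by Friedel–Crafts closure of 3-(2,4,5-trimethoxyphenyl)propanoic acid at its single free ortho carbon, which fixes the C5, C6, C8 methoxy pattern relative to C4 and C1.
5. Ring order: ring A is bought; an auxiliary five-membered ring is closed in step 1 and cut open in step 6; ring B is closed in step 9.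

Key step: step 9

Assumption: the target is treated as the 2-hydroxy-1,4-dione tautomer written in its SMILES, and the locants C1–C8a used in the text are those of this quinone (C1 carbonyl beside C2–OH, C3 alkyl, C4 carbonyl, methoxy groups on C5, C6 and C8).

## Route

Step 1
Reactants: 1 3-(2,4,5-trimethoxyphenyl)propanoic acid
Product: 2 4,6,7-trimethoxy-2,3-dihydro-1H-inden-1-one
Conditions: P2O5/MeSO3H (1:10 w/w), dilute, rt → 40 °C
Reagents that add atoms: none
Why: Intramolecular Friedel–Crafts acylation through the mixed anhydride/acylium ion can reach only the one unsubstituted carbon ortho to the chain (five-membered closure, ortho to a methoxy group), while the other free ring carbon is out of reach of the tether and is shielded between two methoxy groups against intermolecular attack.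

Step 2
Reactants: 3 (S)-butane-1,3-diol
Product: 4 (S)-4-iodobutan-2-ol
Conditions: I2, PPh3, imidazole, CH2Cl2, 0 °C
Reagents that add atoms: iodine, II
Why: Garegg–Samuelsson (Appel-type) iodination is an SN2 displacement of an alkoxyphosphonium ion, so with one equivalent of reagent it takes the unhindered primary hydroxyl group and leaves the C–O bond at the stereocentre untouched.

Step 3
Reactants: 4 (S)-4-iodobutan-2-ol
Product: 5 (S)-tert-butyl[(4-iodobutan-2-yl)oxy]dimethylsilane
Conditions: TBSOTf, 2,6-lutidine, CH2Cl2, 0 °C
Reagents that add atoms: tert-butyldimethylsilyl trifluoromethanesulfonate, CC(C)(C)[Si](C)(C)OS(=O)(=O)C(F)(F)F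
Why: Silylation of the secondary alcohol with the silyl triflate and a non-nucleophilic pyridine base is fast at low temperature and avoids N-alkylation of a nucleophilic base by the primary iodide; the configuration is retained because only the O–H bond reacts.

Step 4
Reactants: 5 (S)-tert-butyl[(4-iodobutan-2-yl)oxy]dimethylsilane; 2 4,6,7-trimethoxy-2,3-dihydro-1H-inden-1-one
Product: 7 1-[(3S)-3-(tert-butyldimethylsilyloxy)butyl]-4,6,7-trimethoxy-2,3-dihydro-1H-inden-1-ol (both C1 epimers), via alkylmagnesium iodide 6 (not isolated)
Conditions: 5, Mg, Et2O, reflux; then added to 2, LaCl3·2LiCl, THF, 0 °C → rt; sat. aq NH4Cl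
Reagents that add atoms: magnesium, [Mg] (retained only in 6)
Why: Magnesium insertion into the primary iodide is followed by Grignard 1,2-addition to the ketone, with LaCl3·2LiCl activating the carbonyl group and tempering the basicity so that enolisation of the indanone is suppressed; the new carbinol centre forms without control, which does not matter because it becomes sp2 in the next step.

Step 5
Reactants: 7 1-[(3S)-3-(tert-butyldimethylsilyloxy)butyl]-4,6,7-trimethoxy-2,3-dihydro-1H-inden-1-ol
Product: 9 3-[(3S)-3-(tert-butyldimethylsilyloxy)butyl]-4,5,7-trimethoxy-1H-indene, via tertiary mesylate 8 (not isolated)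
Conditions: MsCl, Et3N (excess), CH2Cl2, 0 °C → rt
Reagents that add atoms: methanesulfonyl chloride, CS(=O)(=O)Cl (retained only in 8)
Why: Mesylation of the tertiary benzylic alcohol and elimination in the same flask under amine base (alcohol dehydration) should give the ring-conjugated endocyclic alkene, which is favoured over the exocyclic isomer by conjugation and by allylic strain of an alkylidene group against the neighbouring methoxy group, while the absence of acid keeps the silyl ether from capturing the benzylic cation.

Step 6
Reactants: 9 3-[(3S)-3-(tert-butyldimethylsilyloxy)butyl]-4,5,7-trimethoxy-1H-indene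
Product: 11 2-{2-[(4S)-4-(tert-butyldimethylsilyloxy)pentanoyl]-3,4,6-trimethoxyphenyl}acetaldehyde, via cis-diol 10 (not isolated)
Conditions: OsO4 (2 mol %), NaIO4, 2,6-lutidine, 1,4-dioxane/H2O (3:1), rt; crude product used at once
Reagents that add atoms: osmium tetroxide, O=[Os](=O)(=O)=O (oxygen carrier); sodium periodate, [Na+].[O-]I(=O)(=O)=O (terminal oxygen source)
Why: In this Lemieux–Johnson cleavage OsO4 dihydroxylates the only alkene and periodate splits the cis-diol, so the alkyl-bearing indene carbon becomes the C4 ketone and its neighbour the C2 aldehyde, while 2,6-lutidine buffers the medium to protect the silyl ether and the aldol-prone keto aldehyde, and the methoxyarene is inert to both oxidants.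

Step 7
Reactants: 11 2-{2-[(4S)-4-(tert-butyldimethylsilyloxy)pentanoyl]-3,4,6-trimethoxyphenyl}acetaldehyde
Product: 12 2-{2-[(4S)-4-(tert-butyldimethylsilyloxy)pentanoyl]-3,4,6-trimethoxyphenyl}acetic acid
Conditions: NaClO2, NaH2PO4, 2-methyl-2-butene (large excess), t-BuOH/H2O, 0 °C → rt
Reagents that add atoms: sodium chlorite, [Na+].[O-]Cl=O
Why: Pinnick oxidation at about pH 4 converts the aldehyde into the acid without enolising it, and the large excess of alkene scavenger removes the electrophilic chlorine by-product before it can attack the free C7–H of the electron-rich ring.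

Step 8
Reactants: 12 2-{2-[(4S)-4-(tert-butyldimethylsilyloxy)pentanoyl]-3,4,6-trimethoxyphenyl}acetic acid
Product: 13 methyl 2-{2-[(4S)-4-(tert-butyldimethylsilyloxy)pentanoyl]-3,4,6-trimethoxyphenyl}acetate
Conditions: MeI, KHCO3, DMF, rt
Reagents that add atoms: iodomethane, CI
Why: SN2 O-alkylation of the potassium carboxylate gives the open-chain (normal) methyl ester rather than a cyclic pseudo-ester, and hydrogen carbonate is too weak a base to enolise the ketone or start the condensation early.

Step 9
Reactants: 13 methyl 2-{2-[(4S)-4-(tert-butyldimethylsilyloxy)pentanoyl]-3,4,6-trimethoxyphenyl}acetate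
Product: 14 2-[(2S)-2-(tert-butyldimethylsilyloxy)propyl]-5,7,8-trimethoxynaphthalene-1,3-diol
Conditions: NaOMe (3 equiv), degassed MeOH, Ar, 65 °C; then AcOH, 0 °C; extracted under Ar and used without chromatography
Reagents that add atoms: none
Why: Methoxide deprotonates both acidic sites reversibly; the C3 enolate of the C4 aryl ketone adds to the ester carbonyl C2, methoxide leaves, and the 1,3-diketone tautomerises to the aromatic diol, whose conversion into the naphtholate makes the sequence irreversible. This is a Dieckmann-type intramolecular Claisen condensation, the reaction type by which 2-acylarylacetates are turned into naphthalene-1,3-diols. Ring B closes in a favoured 6-(enolendo)-exo-trig mode and only the C2–C3 bond is formed. No stereocentre is created, and the silyloxy carbon is gamma to the ketone, so it can neither epimerise nor be lost by beta-elimination. The step needs site selectivity between two carbanions: the more acidic C1 methylene could reach the C4 ketone only through a four-membered ring, and any O-acylation to an enol lactone is undone by methoxide, so ring size channels all material through C3. Oxygen is excluded because the electron-rich diol is attacked by air at C1, a reaction reserved for the next step.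

Step 10
Reactants: 14 2-[(2S)-2-(tert-butyldimethylsilyloxy)propyl]-5,7,8-trimethoxynaphthalene-1,3-diol
Product: 15 3-[(2S)-2-(tert-butyldimethylsilyloxy)propyl]-2-hydroxy-5,6,8-trimethoxynaphthalene-1,4-dione
Conditions: O2 (1 atm), K2CO3, MeOH, rt; then 1 M HCl, 0 °C
Reagents that add atoms: dioxygen, O=O
Why: In this base-mediated autoxidation of a naphthoresorcinol the naphtholate takes up O2 at C1, the only unsubstituted carbon of ring B and ortho/para to its two oxygens, and the hydroperoxide loses water to give the C1 carbonyl group and hence the 2-hydroxy-1,4-quinone, whose stabilised anion resists further oxidation.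

Step 11
Reactants: 15 3-[(2S)-2-(tert-butyldimethylsilyloxy)propyl]-2-hydroxy-5,6,8-trimethoxynaphthalene-1,4-dione
Product: 16 2-hydroxy-3-[(2S)-2-hydroxypropyl]-5,6,8-trimethoxynaphthalene-1,4-dione
Conditions: HF·pyridine, THF, 0 °C → rt (polyethylene vessel)
Reagents that add atoms: none
Why: Fluoride-driven cleavage of the Si–O bond (desilylation) in a weakly acidic medium leaves the C–O bond and thus the (S) configuration intact, and it avoids the strong acid that would cyclise the side-chain alcohol onto the quinone.

Step 12
Reactants: 16 2-hydroxy-3-[(2S)-2-hydroxypropyl]-5,6,8-trimethoxynaphthalene-1,4-dione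
Product: 18 3-[(2S)-2-acetoxypropyl]-2-hydroxy-5,6,8-trimethoxynaphthalene-1,4-dione (CNP0321270.1), via diacetate 17 (not isolated)
Conditions: Ac2O (3 equiv), pyridine, DMAP (cat.), CH2Cl2, 0 °C → rt; then MeOH, rt; dilute citric acid work-up
Reagents that add atoms: acetic anhydride, CC(=O)OC(C)=O
Why: Exhaustive DMAP-catalysed acetylation esterifies both hydroxyl groups, and because the C2 quinonyl acetate is a vinylogous mixed anhydride (its leaving group is about as acidic as a carboxylic acid) it alone is methanolysed under the same nucleophilic catalysis, leaving the secondary alkyl acetate with the stereocentre untouched.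

## Compound list

1 | 3-(2,4,5-trimethoxyphenyl)propanoic acid | COc1cc(OC)c(CCC(=O)O)cc1OC | starting material
2 | 4,6,7-trimethoxy-2,3-dihydro-1H-inden-1-one | COc1cc(OC)c2c(c1OC)C(=O)CC2 | intermediate
3 | (S)-butane-1,3-diol | OCC[C@H](C)O | starting material
4 | (S)-4-iodobutan-2-ol | ICC[C@H](C)O | intermediate
5 | (S)-tert-butyl[(4-iodobutan-2-yl)oxy]dimethylsilane | ICC[C@H](C)O[Si](C)(C)C(C)(C)C | intermediate
6 | [(3S)-3-(tert-butyldimethylsilyloxy)butyl]magnesium iodide | I[Mg]CC[C@H](C)O[Si](C)(C)C(C)(C)C | intermediate
7 | 1-[(3S)-3-(tert-butyldimethylsilyloxy)butyl]-4,6,7-trimethoxy-2,3-dihydro-1H-inden-1-ol (both C1 epimers) | COc1cc(OC)c2c(c1OC)C(O)(CC[C@H](C)O[Si](C)(C)C(C)(C)C)CC2 | intermediate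
8 | 1-[(3S)-3-(tert-butyldimethylsilyloxy)butyl]-4,6,7-trimethoxy-2,3-dihydro-1H-inden-1-yl methanesulfonate | COc1cc(OC)c2c(c1OC)C(OS(C)(=O)=O)(CC[C@H](C)O[Si](C)(C)C(C)(C)C)CC2 | intermediate
9 | 3-[(3S)-3-(tert-butyldimethylsilyloxy)butyl]-4,5,7-trimethoxy-1H-indene | COc1cc(OC)c2c(c1OC)C(CC[C@H](C)O[Si](C)(C)C(C)(C)C)=CC2 | intermediate
10 | cis-1-[(3S)-3-(tert-butyldimethylsilyloxy)butyl]-4,6,7-trimethoxy-2,3-dihydro-1H-indene-1,2-diol (both cis diastereomers) | COc1cc(OC)c2c(c1OC)C(O)(CC[C@H](C)O[Si](C)(C)C(C)(C)C)C(O)C2 | intermediate
11 | 2-{2-[(4S)-4-(tert-butyldimethylsilyloxy)pentanoyl]-3,4,6-trimethoxyphenyl}acetaldehyde | O=CCc1c(OC)cc(OC)c(OC)c1C(=O)CC[C@H](C)O[Si](C)(C)C(C)(C)C | intermediate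
12 | 2-{2-[(4S)-4-(tert-butyldimethylsilyloxy)pentanoyl]-3,4,6-trimethoxyphenyl}acetic acid | OC(=O)Cc1c(OC)cc(OC)c(OC)c1C(=O)CC[C@H](C)O[Si](C)(C)C(C)(C)C | intermediate
13 | methyl 2-{2-[(4S)-4-(tert-butyldimethylsilyloxy)pentanoyl]-3,4,6-trimethoxyphenyl}acetate | COC(=O)Cc1c(OC)cc(OC)c(OC)c1C(=O)CC[C@H](C)O[Si](C)(C)C(C)(C)C | intermediate
14 | 2-[(2S)-2-(tert-butyldimethylsilyloxy)propyl]-5,7,8-trimethoxynaphthalene-1,3-diol | COc1cc(OC)c2cc(O)c(C[C@H](C)O[Si](C)(C)C(C)(C)C)c(O)c2c1OC | intermediate
15 | 3-[(2S)-2-(tert-butyldimethylsilyloxy)propyl]-2-hydroxy-5,6,8-trimethoxynaphthalene-1,4-dione | COc1cc(OC)c2c(c1OC)C(=O)C(C[C@H](C)O[Si](C)(C)C(C)(C)C)=C(O)C2=O | intermediate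
16 | 2-hydroxy-3-[(2S)-2-hydroxypropyl]-5,6,8-trimethoxynaphthalene-1,4-dione | COc1cc(OC)c2c(c1OC)C(=O)C(C[C@H](C)O)=C(O)C2=O | intermediate
17 | 2-acetoxy-3-[(2S)-2-acetoxypropyl]-5,6,8-trimethoxynaphthalene-1,4-dione | COc1cc(OC)c2c(c1OC)C(=O)C(C[C@H](C)OC(C)=O)=C(OC(C)=O)C2=O | intermediate
18 | 3-[(2S)-2-acetoxypropyl]-2-hydroxy-5,6,8-trimethoxynaphthalene-1,4-dione (CNP0321270.1) | COc1cc(OC)c2c(c1OC)C(=O)C(C[C@H](C)OC(C)=O)=C(O)C2=O | target

## Step count

Total step count: 12.
Longest linear sequence: 11 steps (3 → 18, steps 2 to 12). The branch from 1 runs over 10 steps.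

## Steps most likely to fail

**Step 9 (key step).** The productive ketone enolate may be too scarce beside the more acidic arylacetate position. Saponification of the ester by traces of water, intermolecular condensation or slow loss of the silyl ether in hot methoxide could then overtake ring closure.

The fallback sets out from acid 12 and replaces the thermodynamic alkoxide condensation by a kinetic, magnesium-templated acylation with an active ester. Acid 12 is coupled with pentafluorophenol (EDC·HCl, CH2Cl2, rt) to give the pentafluorophenyl ester F1. Treatment with MgBr2·OEt2 and i-Pr2NEt in CH2Cl2 under argon then enolises the magnesium-bound C4 ketone softly at C3. The enolate is acylated irreversibly by the neighbouring active ester. After a mild acidic work-up the route is rejoined at diol 14.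

**Step 4.** Deprotonation of the indanone by the basic organometallic reagent, and Wurtz-type coupling during magnesium insertion, would return the ketone unchanged. The following dehydration adds the risk of a misplaced double bond or of silyl loss by neighbouring-group capture.

The fallback sets out from 2 and 5 and builds the same C–C bond by cross-coupling on an sp2 carbon whose double bond is already in place. Indanone 2 is converted (KN(SiMe3)2, THF, −78 °C, then PhNTf2) into 4,5,7-trimethoxy-1H-inden-3-yl trifluoromethanesulfonate F2. Iodide 5 is converted with Zn dust and LiCl in THF into [(3S)-3-(tert-butyldimethylsilyloxy)butyl]zinc iodide F3. Negishi coupling of the two with catalytic PdCl2(dppf) in THF at 50 °C comes back to the route at indene 9, so steps 4 and 5 both fall away.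

**Step 6.** Oxidative damage to the trimethoxy ring, or self-condensation of the keto aldehyde (intramolecular aldol closure and aromatisation) during cleavage and handling, would erode the material. The aldehyde must also survive into the chlorite oxidation.

The fallback sets out from indene 9 and never passes through an aldehyde. Dihydroxylation with catalytic OsO4 and N-methylmorpholine N-oxide (acetone/H2O) gives diol 10, this time isolated. Parikh–Doering oxidation (SO3·pyridine, DMSO, Et3N) of its secondary alcohol gives the alpha-ketol 1-[(3S)-3-(tert-butyldimethylsilyloxy)butyl]-1-hydroxy-4,6,7-trimethoxy-1,3-dihydro-2H-inden-2-one F4. Criegee-type cleavage of this ketol with Pb(OAc)4 in MeOH/CH2Cl2 at 0 °C delivers the aryl ketone and the methyl ester in one operation. The route is rejoined at keto ester 13, so steps 7 and 8 fall away.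

## Further compounds

F1 | step 9 | pentafluorophenyl 2-{2-[(4S)-4-(tert-butyldimethylsilyloxy)pentanoyl]-3,4,6-trimethoxyphenyl}acetate | O=C(Cc1c(OC)cc(OC)c(OC)c1C(=O)CC[C@H](C)O[Si](C)(C)C(C)(C)C)Oc1c(F)c(F)c(F)c(F)c1F
F2 | step 4 | 4,5,7-trimethoxy-1H-inden-3-yl trifluoromethanesulfonate | COc1cc(OC)c2c(c1OC)C(OS(=O)(=O)C(F)(F)F)=CC2
F3 | step 4 | [(3S)-3-(tert-butyldimethylsilyloxy)butyl]zinc iodide | I[Zn]CC[C@H](C)O[Si](C)(C)C(C)(C)C
F4 | step 6 | 1-[(3S)-3-(tert-butyldimethylsilyloxy)butyl]-1-hydroxy-4,6,7-trimethoxy-1,3-dihydro-2H-inden-2-one (both C1 epimers) | COc1cc(OC)c2c(c1OC)C(O)(CC[C@H](C)O[Si](C)(C)C(C)(C)C)C(=O)C2
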